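## Retrosynthetic overview

1. Last bonds: hydroxide opening of an enol lactone ⇐ catalyst-controlled dearomative C-prenylation of a C-lavandulyl tricyclic phenol (creates the quaternary carbon and the cyclohexadienone).
2. Aryl–CH2(lavandulyl) bond ⇐ Negishi coupling of an aryl iodide with an (R)-lavandulylzinc reagent; lavandulyl stereocentre ⇐ Evans deconjugative prenylation of a senecioyl imide.
3. Chromanone ring ⇐ biomimetic, quinine-catalysed cis-selective oxa-Michael closure of an ortho-hydroxyaryl tigloyl ketone (two stereocentres).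
4. Lactone (neoflavonoid) ring ⇐ biomimetic catalytic asymmetric annulation of a cinnamoyl unit onto symmetric phloroglucinol (CHPh stereocentre), then Friedel–Crafts tigloylation.
5. Ring order: aromatic ring (bought) → lactone ring → chromanone ring → aromatic ring dearomatised to the dienone; the lactone ring is opened at the end.

Assumption: the sense of induction of each chiral organocatalyst (HyperBTM, quinine) is taken from its accepted model or closest precedent; the antipodal or pseudo-enantiomeric catalyst is used if an assay shows the opposite sense. The Trost ligand enantiomer is chosen by assay to deliver the drawn configuration.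

## Route

Step 1
Reactants: 1 phloroglucinol (benzene-1,3,5-triol); 2 (E,E)-cinnamic anhydride
Product: 3 (S)-5,7-dihydroxy-4-phenylchroman-2-one
Conditions: (2R,3S)-HyperBTM (10 mol%), i-Pr2NEt (1.2 equiv), 1 in excess (3 equiv), THF, −20 °C → rt
Reagents that add atoms: cinnamic anhydride 2, O=C(/C=C/c1ccccc1)OC(=O)/C=C/c1ccccc1
Why: Proposed new method: the isothiourea is acylated by 2 to an s-cis α,β-unsaturated acyl ammonium ion whose β-face anti to the catalyst phenyl is attacked by a ring carbon of 1 (a soft, trione-like C-nucleophile), the neighbouring phenol then lactonises and releases the catalyst, so C4 is set as S under catalyst control while reversible O-cinnamoylation funnels to the lactone and the symmetry of 1 removes any regiochemical issue; the closest known reaction type is the isothiourea-catalysed Michael addition–lactonisation of 1,3-dicarbonyl compounds with α,β-unsaturated acyl ammonium ions.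

Step 2
Reactants: 3 (S)-5,7-dihydroxy-4-phenylchroman-2-one; 4 tigloyl chloride [(E)-2-methylbut-2-enoyl chloride]
Product: 5 (S)-5,7-dihydroxy-8-[(E)-2-methylbut-2-enoyl]-4-phenylchroman-2-one
Conditions: AlCl3 (4 equiv), PhNO2, 0 °C → rt, cold aqueous HCl quench
Reagents that add atoms: tigloyl chloride 4, C/C=C(\C)C(Cl)=O
Why: Friedel–Crafts acylation of the phloroglucinol nucleus, expected at C8 (ortho to 7-OH, para to 5-OH, flanked by the small lactone oxygen) by analogy with the 8-acylation of 5,7-dihydroxy-4-substituted coumarins; no stereocentre is touched.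

Step 3
Reactants: 5 (S)-5,7-dihydroxy-8-[(E)-2-methylbut-2-enoyl]-4-phenylchroman-2-one
Product: 6 (4S,8R,9S)-5-hydroxy-8,9-dimethyl-4-phenyl-3,4,8,9-tetrahydro-2H,10H-pyrano[2,3-f]chromene-2,10-dione
Conditions: quinine (20 mol%), PhCl, 14 °C
Reagents that add atoms: none
Why: Cinchona-alkaloid-catalysed intramolecular oxa-Michael addition of the only hydroxyl ortho to the enone (7-OH), in which quinine directs the phenol to one enone face and kinetic protonation of the enol gives the cis-2,3-dimethylchromanone, setting C8 as R and C9 as S as known for 7-hydroxy-8-tigloylcoumarins.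

Step 4
Reactants: 6 (4S,8R,9S)-5-hydroxy-8,9-dimethyl-4-phenyl-3,4,8,9-tetrahydro-2H,10H-pyrano[2,3-f]chromene-2,10-dione
Product: 7 (4S,8R,9S)-5-hydroxy-6-iodo-8,9-dimethyl-4-phenyl-3,4,8,9-tetrahydro-2H,10H-pyrano[2,3-f]chromene-2,10-dione
Conditions: NIS (1.05 equiv), MeCN, 0 °C, dark
Reagents that add atoms: N-iodosuccinimide, O=C1CCC(=O)N1I
Why: Electrophilic aromatic iodination at the single free, oxygen-activated ring position (C6) under neutral conditions that leave the lactone and the cis-chromanone untouched.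

Step 5
Reactants: 8 (R)-4-benzyloxazolidin-2-one; 9 3-methylbut-2-enoyl chloride
Product: 11 (R)-4-benzyl-3-(3-methylbut-2-enoyl)oxazolidin-2-one, via lithium oxazolidinide 10 (not isolated)
Conditions: n-BuLi, THF, −78 °C; then 9, −78 → 0 °C
Reagents that add atoms: 3-methylbut-2-enoyl chloride 9, CC(C)=CC(Cl)=O
Why: N-acylation of the lithiated Evans auxiliary at low temperature, which avoids vinylketene formation (deconjugation) from the unsaturated acid chloride.

Step 6
Reactants: 11 (R)-4-benzyl-3-(3-methylbut-2-enoyl)oxazolidin-2-one; 12 prenyl bromide (1-bromo-3-methylbut-2-ene)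
Product: 14 (R)-4-benzyl-3-[(R)-5-methyl-2-(prop-1-en-2-yl)hex-4-enoyl]oxazolidin-2-one, via sodium dienolate 13 (not isolated)
Conditions: NaN(SiMe3)2, THF, −78 °C; then 12 (3 equiv), −78 → −30 °C
Reagents that add atoms: prenyl bromide 12, CC(C)=CCBr
Why: Evans deconjugative α-alkylation in which γ-deprotonation gives the chelated Z-dienolate that is prenylated at the α-carbon on the face opposite the benzyl group, setting the lavandulyl stereocentre as R.

Step 7
Reactants: 14 (R)-4-benzyl-3-[(R)-5-methyl-2-(prop-1-en-2-yl)hex-4-enoyl]oxazolidin-2-one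
Product: 15 (R)-lavandulol [(R)-5-methyl-2-(prop-1-en-2-yl)hex-4-en-1-ol]
Conditions: LiBH4, THF, 0 °C
Reagents that add atoms: none
Why: Reductive cleavage of the imide by borohydride releases the primary alcohol and the recoverable auxiliary without epimerising the α-stereocentre.

Step 8
Reactants: 15 (R)-lavandulol
Product: 16 (R)-lavandulyl iodide [(R)-3-(iodomethyl)-2,6-dimethylhepta-1,5-diene]
Conditions: I2, PPh3, imidazole, CH2Cl2, 0 °C
Reagents that add atoms: iodine, II
Why: Appel-type iodination (Garegg–Samuelsson conditions) by SN2 displacement at the primary carbon, so the adjacent stereocentre is not involved.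

Step 9
Reactants: 16 (R)-lavandulyl iodide; 7 (4S,8R,9S)-5-hydroxy-6-iodo-8,9-dimethyl-4-phenyl-3,4,8,9-tetrahydro-2H,10H-pyrano[2,3-f]chromene-2,10-dione
Product: 19 (4S,8R,9S)-5-hydroxy-8,9-dimethyl-6-[(2S)-5-methyl-2-(prop-1-en-2-yl)hex-4-en-1-yl]-4-phenyl-3,4,8,9-tetrahydro-2H,10H-pyrano[2,3-f]chromene-2,10-dione, via lavandulyllithium 17 (not isolated), via lavandulylzinc bromide 18 (not isolated)
Conditions: 16 (1.5 equiv), t-BuLi (2.1 equiv per iodide), Et2O/pentane, −78 °C; ZnBr2, THF, −78 → 0 °C; then slow addition to 7, Pd(OAc)2 (5 mol%), SPhos (10 mol%), THF, 25 °C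
Reagents that add atoms: none
Why: Negishi sp3–sp2 cross-coupling in which polar iodine–lithium exchange and transmetalation to zinc avoid radical vinyl migration and leave the β-stereocentre untouched, while base-free Pd/SPhos coupling of the alkylzinc halide outruns its protonation by the free phenol and spares the cis-chromanone.

Step 10
Reactants: 19 (the C6-lavandulyl tricyclic phenol from step 9); 20 prenyl acetate (3-methylbut-2-en-1-yl acetate)
Product: 22 (3S)-3-[(2R,3S,8S)-5-hydroxy-2,3-dimethyl-8-(3-methylbut-2-en-1-yl)-8-[(2S)-5-methyl-2-(prop-1-en-2-yl)hex-4-en-1-yl]-4,7-dioxo-3,4,7,8-tetrahydro-2H-chromen-6-yl]-3-phenylpropanoic acid, via dearomatised enol lactone 21 (not isolated)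
Conditions: Pd2(dba)3·CHCl3 (2.5 mol%), DACH-phenyl Trost ligand (7.5 mol%, enantiomer selected for (6S)-21), 20 (1.5 equiv), Li2CO3, dioxane, 25 °C; then LiOH, THF/H2O, 0 °C; 1 M HCl to pH 3
Reagents that add atoms: prenyl acetate 20, CC(C)=CCOC(C)=O; lithium hydroxide in water, [Li+].[OH-]
Why: Proposed new method: a Pd-catalysed asymmetric allylic alkylative dearomatisation (Tsuji–Trost) in which the phenolate of 19 attacks the unsubstituted terminus of the π-prenyl palladium complex through C6, any O-prenyl ether being re-ionised because the acylphenolate is a good leaving group, and the chiral pocket of the Trost ligand selects the face of the planar phenolate to set the quaternary carbon as S, after which hydroxide opens the activated enol lactone while the resulting vinylogous-acid anion protects the cis-chromanone from enolisation; the closest known reaction types are the Pd/Trost-ligand intermolecular allylic dearomatisation of substituted naphthols and the linear-selective asymmetric prenylation of oxindoles.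

## Compound list

1 | phloroglucinol (benzene-1,3,5-triol) | Oc1cc(O)cc(O)c1 | starting material
2 | (E,E)-cinnamic anhydride | O=C(/C=C/c1ccccc1)OC(=O)/C=C/c1ccccc1 | starting material
3 | (S)-5,7-dihydroxy-4-phenylchroman-2-one | O=C1C[C@@H](c2ccccc2)c2c(O)cc(O)cc2O1 | intermediate
4 | tigloyl chloride, (E)-2-methylbut-2-enoyl chloride | C/C=C(\C)C(Cl)=O | starting material
5 | (S)-5,7-dihydroxy-8-[(E)-2-methylbut-2-enoyl]-4-phenylchroman-2-one | O=C1C[C@@H](c2ccccc2)c2c(O)cc(O)c(C(=O)/C(C)=C/C)c2O1 | intermediate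
6 | (4S,8R,9S)-5-hydroxy-8,9-dimethyl-4-phenyl-3,4,8,9-tetrahydro-2H,10H-pyrano[2,3-f]chromene-2,10-dione (cis-8,9-dimethyl) | O=C1C[C@@H](c2ccccc2)c2c(O)cc3O[C@H](C)[C@H](C)C(=O)c3c2O1 | intermediate
7 | (4S,8R,9S)-5-hydroxy-6-iodo-8,9-dimethyl-4-phenyl-3,4,8,9-tetrahydro-2H,10H-pyrano[2,3-f]chromene-2,10-dione | O=C1C[C@@H](c2ccccc2)c2c(O)c(I)c3O[C@H](C)[C@H](C)C(=O)c3c2O1 | intermediate
8 | (R)-4-benzyloxazolidin-2-one | O=C1N[C@H](Cc2ccccc2)CO1 | starting material
9 | 3-methylbut-2-enoyl chloride (senecioyl chloride) | CC(C)=CC(Cl)=O | starting material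
10 | lithium (R)-4-benzyl-2-oxooxazolidin-3-ide | [Li+].O=C1[N-][C@H](Cc2ccccc2)CO1 | intermediate
11 | (R)-4-benzyl-3-(3-methylbut-2-enoyl)oxazolidin-2-one | CC(C)=CC(=O)N1[C@H](Cc2ccccc2)COC1=O | intermediate
12 | prenyl bromide (1-bromo-3-methylbut-2-ene) | CC(C)=CCBr | starting material
13 | sodium (Z)-dienolate of 11 | [Na+].C=C(C)/C=C(\[O-])N1[C@H](Cc2ccccc2)COC1=O | intermediate
14 | (R)-4-benzyl-3-[(R)-5-methyl-2-(prop-1-en-2-yl)hex-4-enoyl]oxazolidin-2-one | C=C(C)[C@@H](CC=C(C)C)C(=O)N1[C@H](Cc2ccccc2)COC1=O | intermediate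
15 | (R)-lavandulol, (R)-5-methyl-2-(prop-1-en-2-yl)hex-4-en-1-ol | C=C(C)[C@@H](CC=C(C)C)CO | intermediate
16 | (R)-lavandulyl iodide, (R)-3-(iodomethyl)-2,6-dimethylhepta-1,5-diene | C=C(C)[C@@H](CC=C(C)C)CI | intermediate
17 | [(2R)-5-methyl-2-(prop-1-en-2-yl)hex-4-en-1-yl]lithium (lavandulyllithium) | [Li]C[C@H](CC=C(C)C)C(C)=C | intermediate
18 | [(2R)-5-methyl-2-(prop-1-en-2-yl)hex-4-en-1-yl]zinc bromide (lavandulylzinc bromide) | Br[Zn]C[C@H](CC=C(C)C)C(C)=C | intermediate
19 | (4S,8R,9S)-5-hydroxy-8,9-dimethyl-6-[(2S)-5-methyl-2-(prop-1-en-2-yl)hex-4-en-1-yl]-4-phenyl-3,4,8,9-tetrahydro-2H,10H-pyrano[2,3-f]chromene-2,10-dione | O=C1C[C@@H](c2ccccc2)c2c(O)c(C[C@H](CC=C(C)C)C(C)=C)c3O[C@H](C)[C@H](C)C(=O)c3c2O1 | intermediate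
20 | prenyl acetate (3-methylbut-2-en-1-yl acetate) | CC(C)=CCOC(C)=O | starting material
21 | (4S,6S,8R,9S)-8,9-dimethyl-6-(3-methylbut-2-en-1-yl)-6-[(2S)-5-methyl-2-(prop-1-en-2-yl)hex-4-en-1-yl]-4-phenyl-3,4,8,9-tetrahydro-2H-pyrano[2,3-f]chromene-2,5,10(6H)-trione | C=C(C)[C@@H](CC=C(C)C)C[C@]1(CC=C(C)C)C(=O)C3=C(OC(=O)C[C@H]3c4ccccc4)C2=C1O[C@H](C)[C@H](C)C2=O | intermediate
22 | (3S)-3-[(2R,3S,8S)-5-hydroxy-2,3-dimethyl-8-(3-methylbut-2-en-1-yl)-8-[(2S)-5-methyl-2-(prop-1-en-2-yl)hex-4-en-1-yl]-4,7-dioxo-3,4,7,8-tetrahydro-2H-chromen-6-yl]-3-phenylpropanoic acid (CNP0150579.2) | C=C(C)[C@@H](CC=C(C)C)C[C@]1(CC=C(C)C)C(=O)C([C@@H](CC(=O)O)c2ccccc2)=C(O)C2=C1O[C@H](C)[C@H](C)C2=O | target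

## Step count and risks

Total step count: 10. Longest linear sequence: 6 steps (steps 1, 2, 3, 4, 9, 10; the side-chain branch 5, 6, 7, 8, 9, 10 is equally long).

The three steps most likely to fail:

**Step 1 (asymmetric cinnamoyl annulation of free phloroglucinol).** O-cinnamoylation may not revert, bis-annulation may compete, and the enantioselectivity is untested on a triphenol. The fallback sets out from 1 and replaces the organocatalytic annulation by a coumarin route. A ZnCl2-mediated von Pechmann condensation of 1 with ethyl propiolate (100 °C) gives 5,7-dihydroxycoumarin F1. Hayashi-type asymmetric conjugate addition of PhB(OH)2 to F1 with Rh(acac)(C2H4)2 and (S)-Segphos (dioxane/H2O, 60 °C) then sets the 4S centre by metal catalysis and comes back to the route at 3.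

**Step 9 (Negishi coupling of the β-branched alkylzinc with the hindered iodophenol).** The free phenol may protonate the zinc reagent, and the allylic tertiary β-hydrogen invites β-hydride elimination and reduction of 7 back to 6. The fallback sets out from 16 and 7 and changes the organometallic partner and the transmetalation manifold. Lavandulyllithium made from 16 is trapped with 9-methoxy-9-borabicyclo[3.3.1]nonane to give the lithium B-lavandulyl-B-methoxy borate F2. This is coupled with the phenolate of 7 in a B-alkyl Suzuki–Miyaura reaction (PdCl2(dppf), AsPh3, K3PO4, DMF/H2O, 25 °C), which tolerates the acidic proton, and comes back to the route at 19.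

**Step 10 (Pd-catalysed dearomative prenylation).** O-allylation may persist, attack may occur at the ring-fusion carbon, and the ligand may give a poor C6 epimer ratio. The fallback sets out from 19 and delivers the prenyl group intramolecularly instead of through a π-allyl complex. Cu-catalysed O-alkylation with 3-chloro-3-methylbut-1-yne (CuCl2 cat., DBU, MeCN, 0 °C) gives the aryl 1,1-dimethylpropargyl ether F3. Semi-hydrogenation (H2, Pd/CaCO3 poisoned with Pb(OAc)2, quinoline) gives the aryl 1,1-dimethylallyl ether F4. Aromatic Claisen rearrangement of F4 (toluene, 80 °C) places a linear prenyl group on C6 and gives 21 together with its C6 epimer, which is removed by preparative HPLC. The route is rejoined at 21, which is hydrolysed as in step 10.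

## Further compounds

F1 | step 1 | 5,7-dihydroxy-2H-chromen-2-one (5,7-dihydroxycoumarin) | O=c1ccc2c(O)cc(O)cc2o1
F2 | step 9 | lithium 9-methoxy-9-[(2R)-5-methyl-2-(prop-1-en-2-yl)hex-4-en-1-yl]-9-boranuidabicyclo[3.3.1]nonane (B-lavandulyl-B-methoxy borate) | [Li+].CO[B-]1(C[C@H](CC=C(C)C)C(C)=C)C2CCCC1CCC2
F3 | step 10 | (4S,8R,9S)-8,9-dimethyl-5-[(2-methylbut-3-yn-2-yl)oxy]-6-[(2S)-5-methyl-2-(prop-1-en-2-yl)hex-4-en-1-yl]-4-phenyl-3,4,8,9-tetrahydro-2H,10H-pyrano[2,3-f]chromene-2,10-dione | O=C1C[C@@H](c2ccccc2)c2c(OC(C)(C)C#C)c(C[C@H](CC=C(C)C)C(C)=C)c3O[C@H](C)[C@H](C)C(=O)c3c2O1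
F4 | step 10 | (4S,8R,9S)-8,9-dimethyl-5-[(2-methylbut-3-en-2-yl)oxy]-6-[(2S)-5-methyl-2-(prop-1-en-2-yl)hex-4-en-1-yl]-4-phenyl-3,4,8,9-tetrahydro-2H,10H-pyrano[2,3-f]chromene-2,10-dione | O=C1C[C@@H](c2ccccc2)c2c(OC(C)(C)C=C)c(C[C@H](CC=C(C)C)C(C)=C)c3O[C@H](C)[C@H](C)C(=O)c3c2O1
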